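The runs come from a simulation on assumed constants.

Between 2.50 min and 5.00 min, free monomer in the teal run falls with a late slope of 0.140 /min, and I build on that number. The new flasks differ by temperature.

| flask | free monomer | initiator | temperature | remark | time |
|---|---|---|---|---|---|
| grey | 1.5 M | 5 mol% | −10 °C | run made earlier |  |
| teal | 1.5 M | 20 mol% | 23 °C | run made earlier |  |
| Sunday's | 1.5 M | 10 mol% | 35 °C |  | 4.0 min |
| Friday's | 1.5 M | 10 mol% | −5 °C |  | 4.0 min |
| Monday's | 1.5 M | 10 mol% | −25 °C |  | 4.0 min |
| Wednesday's | 1.5 M | 10 mol% | 15 °C |  | 4.0 min |

| run | time / min | monomer in chains / % | free monomer / % |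
|---|---|---|---|
| grey | 1.50 | 0 | 100 |
| grey | 5.00 | 1 | 100 |
| grey | 8.00 | 2 | 95 |
| grey | 12.0 | 4 | 99 |
| grey | 20.0 | 5 | 96 |
| grey | 25.0 | 6 | 95 |
| grey | 30.0 | 8 | 91 |
| teal | 0.417 | 6 | 90 |
| teal | 0.833 | 17 | 83 |
| teal | 1.33 | 23 | 75 |
| teal | 1.50 | 26 | 74 |
| teal | 2.50 | 36 | 61 |
| teal | 4.00 | 48 | 50 |
| teal | 5.00 | 56 | 43 |

(scatter of a reading: 1.5 percentage points)

* the best flask by amount of monomer in chains, in percent of the free monomer charged; "all alike" if 1.5 percentage points covers them all (Sunday's / Friday's / Monday's / Wednesday's / all alike)
* amount of monomer in chains at the end, in percent of the free monomer charged, Sunday's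
* amount of monomer in chains at the end, in percent of the free monomer charged, Friday's
* amount of monomer in chains at the end, in percent of the free monomer charged, Monday's
* amount of monomer in chains at the end, in percent of the free monomer charged, Wednesday's

- the analysis behind the earlier runs scatters by 1.5 percentage points, standard deviation
- a reading or a percentage of monomer in chains counts all its forms, free or not

I read the slope as propagation on living ends, the growing chain ends, and I suppose that each initiator starts one living end and takes one free monomer in doing so. Dividing by the teal charge of initiator gives a propagation constant k_p of 0.466 /M/min at 23 °C. The fall of free monomer from the charge to the last grey reading, divided by the grey charge of initiator, reads 0.0419 /M/min at −10 °C. The activation energy therefore reads 47.3 kJ/mol, a rough value, for it rests on one grey reading with a scatter of 1.5 percentage points. At 35 °C, k_p reads 0.985 /M/min.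

Sunday's then has 0.148 /min. This is the ceiling constant k_c: k_p times the charged initiator concentration, the pseudo-first-order constant of free monomer once every initiator has become a living end. With every living end standing from the start, Sunday's reaches 50.2% in chains, so I commit to a figure just under that.

The forecast, whose ground is “Both runs follow first-order monomer consumption”, names Sunday's as best, with 54%, 3.3%, 0.5% and 17% for Sunday's, Friday's, Monday's and Wednesday's. Its Sunday's figure stands above my ceiling.

The flasks give 47.6%, 3.41%, 0.309% and 18.3% in that order, and Sunday's is best.

    free monomer + living end → monomer in chains + living end, rate k1*[living end]*[free monomer] (k = 0.0160 /M/s, Ea = 47.0 kJ/mol)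
    crystals ⇌ monomer in chains, rate k2*(cs2 - [monomer in chains]) while solid is left; crystals form when [monomer in chains] > cs2 (solubility = 0.200 M, k = 0.0640 /s)
    free monomer + initiator → living end + monomer in chains (k = 0.0470 /M/s, Ea = 67.0 kJ/mol)
    (constants at 35 °C)

Sunday's ends under the ceiling: from 2.00 min to 4.00 min its free monomer falls with a slope of 0.144 /min against k_c of 0.148 /min, with living end at 0.150 M. The falling level of initiator, 0.0987% of its own charge at 2.00 min, and the time given act together on Sunday's figure: with the initiator level held Sunday's reads 98.1% in the same time, and after 40.0 min it reads 99.7%. At 15 °C the ceiling constant is 0.0410 /min, which puts the floor of free monomer in Wednesday's after 40.0 min at 17.4%, and that flask holds 19.1%.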